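Late in the autumn run [target] flattens: it reads 0.0250 M at 130 s and 0.0256 M at 160 s, a step smaller than the scatter of 8 × 10⁻⁴ M.

- autumn run (time / s: [target] / M): 27: 0.0092; 53: 0.0151; 80: 0.0216; 110: 0.0235; 130: 0.0250; 160: 0.0256
- spring run (time / s: [target] / M): 27: 0.0422; 53: 0.0496; 80: 0.0528; 110: 0.0548; 130: 0.0548; 160: 0.0545

(scatter of a reading: 8 × 10⁻⁴ M)

| setting | autumn | spring | noon |
|---|---|---|---|
| substrate | 0.100 M | 0.100 M | 0.300 M |
| partner | 0.120 M | 0.120 M | 0.0400 M |
| target |  | 0.0300 M |  |
| time |  |  | 160 s |

- Overall: substrate + partner -> target.
- Constant volume, constant temperature.
- "The second partner" is partner.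

- target in the noon run at 160 s, as a share of the substrate charged

The bench rule reads a flat curve against the limiting reagent, which in autumn is the substrate, charged at 0.100 M against 0.120 M of partner. The plateau share, the target at the last reading per unit of limiting reagent charged, is then 25.6 % in autumn, about a quarter. In the noon flask the partner is the limiting reagent, so the rule, as reckoned here, gives 0.0102 M of target, or 3.41 % of the substrate charged. The noon substrate can lose at most 13.3 % of its charge, so [substrate] may be frozen and the partner treated as pseudo-first-order. If the rate follows [substrate][partner], noon starts like autumn, since the products of the charges are equal, and the autumn slope up to the first reading, 3.41 × 10⁻⁴ M s⁻¹, if held constant, gives that amount in 30.1 s, well inside 160 s. The border of the rule is the ratio of the excess charge to the limiting charge: 1.20 in autumn and spring alike, but 7.50 in noon, so the share is carried beyond the ratio at which it was read, and the noon reading at 160 s is the one to watch.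

The forecast gives 7.2 %, “limited by the partner”, which is above the reckoning here.

The noon run gives 4.63 %, within the margin of the forecast.

    substrate + partner → target (0.03480 M⁻¹ s⁻¹)
    substrate + partner → side product (0.04350 M⁻¹ s⁻¹)
    target → decomposed product (0.002600 s⁻¹)
    substrate + partner + target → 2 target (0.7290 M⁻² s⁻¹)

The fit with the true steps forecasts 4.56 % for noon. Reckoned per unit of limiting reagent, the noon target at 160 s is 34.7 % of the partner charged, above the autumn share, while the spring run, charged in the autumn ratio of substrate to partner with 0.0300 M of target added, read a gain of 24.5 % of its substrate by 160 s.

The numbers in the tables were computed with made-up constants, and the scatter is random.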